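**Plan**

Atom labels: side chain C1′ (benzylic, on the quinone ring) to C5′ (on C1 of the cyclohexene ring); cyclohexene ring C1 (quaternary), C2 (CH–CH3), C3=C4, C5, C6.

1. The quinone is traced back to the 3-substituted 1,2,4,5-tetramethoxybenzene 15 (one O–CH3 hydrolysis, one arene oxidation).
2. The side chain is cut at C1′–C2′ and C3′–CH3. The (E)-C2′=C3′ alkene carries its C3′ methyl cis to the benzylic C1′, which is the pattern left by syn methylmetalation of a terminal alkyne and coupling at the metalated carbon. The pieces are alkyne 8, AlMe3 13 and benzylic chloride 12.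
3. Alkyne 8 is cut at C2′≡C3′ (one-carbon homologation) and C4′–C5′ (olefination) to ring aldehyde 3. Its ring is opened across C1–C2 and C5–C6 into methacrolein and (E)-3-methylpenta-1,3-diene.
4. Forward: the cyclohexene ring forms first (step 1), the chain grows to the alkyne (steps 2–5), the arene is made separately (steps 6–7), the two are joined with the methyl group in step 8, and the quinone is unveiled last (steps 9–10).
5. Stereochemistry: C1 and C2 are both set in the catalytic enantioselective endo Diels–Alder reaction. The E alkene comes from syn carbometalation and a stereoretentive coupling.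

Key step: step 8

Assumption: the (S)-configured oxazaborolidinium catalyst is taken to leave open the Cα-Re face of bound methacrolein; if the sense proved opposite, the mirror-image catalyst would be used with no other change.

**Route**

Step 1
Reactants: 1 methacrolein; 2 (E)-3-methylpenta-1,3-diene
Product: 3 (1S,2R)-1,2,3-trimethylcyclohex-3-ene-1-carbaldehyde
Conditions: B-(o-tolyl) oxazaborolidine of (S)-α,α-diphenylprolinol protonated with HNTf2 (20 mol%), CH2Cl2, −78 → −40 °C
Reagents that add atoms: none
Why: Enantioselective Diels–Alder reaction under chiral oxazaborolidinium catalysis, in which the terminal methyl of the diene steers its substituted terminus to Cα of the enal (forming C1–C2 and C5–C6), the formyl group sits endo and so ends cis to the C2 methyl, and the catalyst blocks one enal face so that the diene adds to the Cα-Re face, setting C1 (S) and C2 (R) in one event.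

Step 2
Reactants: 3 (1S,2R)-1,2,3-trimethylcyclohex-3-ene-1-carbaldehyde
Product: 4 methyl (2E)-3-[(1R,2R)-1,2,3-trimethylcyclohex-3-en-1-yl]prop-2-enoate
Conditions: (MeO)2P(O)CH2CO2Me, NaH, THF, 0 °C → rt
Reagents that add atoms: trimethyl phosphonoacetate, COC(=O)CP(=O)(OC)OC
Why: Horner–Wadsworth–Emmons olefination of a non-enolisable neopentyl-type aldehyde, which should give the E-enoate by syn elimination of phosphate while the quaternary C1 cannot epimerise.

Step 3
Reactants: 4 methyl (2E)-3-[(1R,2R)-1,2,3-trimethylcyclohex-3-en-1-yl]prop-2-enoate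
Product: 5 methyl 3-[(1R,2S)-1,2,3-trimethylcyclohex-3-en-1-yl]propanoate
Conditions: Mg turnings, MeOH, rt
Reagents that add atoms: none
Why: Dissolving-metal conjugate reduction, in which magnesium in methanol transfers electrons only to the conjugated enoate, so the isolated trisubstituted C3=C4 alkene and both stereocentres should stay intact (the C2 descriptor changes only through the priority rules).

Step 4
Reactants: 5 methyl 3-[(1R,2S)-1,2,3-trimethylcyclohex-3-en-1-yl]propanoate
Product: 7 3-[(1R,2S)-1,2,3-trimethylcyclohex-3-en-1-yl]propanal, via diisobutylaluminium hemiacetal 6 (not isolated)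
Conditions: i-Bu2AlH (1.05 equiv), CH2Cl2, −78 °C; then MeOH, aq. potassium sodium tartrate
Reagents that add atoms: none
Why: Partial reduction of an ester with i-Bu2AlH, in which one hydride adds at −78 °C and the aluminium hemiacetal 6 should persist until work-up releases the aldehyde without over-reduction.

Step 5
Reactants: 7 3-[(1R,2S)-1,2,3-trimethylcyclohex-3-en-1-yl]propanal
Product: 8 (5R,6S)-5-(but-3-yn-1-yl)-1,5,6-trimethylcyclohex-1-ene
Conditions: dimethyl (1-diazo-2-oxopropyl)phosphonate, K2CO3, MeOH, 0 °C → rt
Reagents that add atoms: dimethyl (1-diazo-2-oxopropyl)phosphonate, CC(=O)C(=[N+]=[N-])P(=O)(OC)OC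
Why: Seyferth–Gilbert homologation in the Ohira–Bestmann variant, in which the diazophosphonate anion freed by methanolysis adds to the aldehyde and loss of phosphate and N2 with a 1,2-hydride shift should give the terminal alkyne under base too mild to affect the remote stereocentres.

Step 6
Reactants: 9 1,2,4,5-tetramethoxybenzene
Product: 11 (2,3,5,6-tetramethoxyphenyl)methanol, via (2,3,5,6-tetramethoxyphenyl)lithium 10 (not isolated)
Conditions: n-BuLi, TMEDA, THF, 0 °C; then (CH2O)n, 0 °C → rt; H2O
Reagents that add atoms: paraformaldehyde (as formaldehyde), C=O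
Why: Directed ortho-metalation followed by hydroxymethylation, in which the ring hydrogen flanked by two methoxyls is removed by n-BuLi and the aryllithium adds to formaldehyde released from the polymer.

Step 7
Reactants: 11 (2,3,5,6-tetramethoxyphenyl)methanol
Product: 12 3-(chloromethyl)-1,2,4,5-tetramethoxybenzene
Conditions: SOCl2, pyridine, CH2Cl2, 0 °C
Reagents that add atoms: thionyl chloride, O=S(Cl)Cl
Why: Chlorodehydroxylation of an activated benzylic alcohol with thionyl chloride, with pyridine trapping HCl so that the electron-rich ring is not alkylated by its own benzylic cation.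

Step 8
Reactants: 8 (5R,6S)-5-(but-3-yn-1-yl)-1,5,6-trimethylcyclohex-1-ene; 13 trimethylaluminium; 12 3-(chloromethyl)-1,2,4,5-tetramethoxybenzene
Product: 15 3-[(2E)-3-methyl-5-[(1R,2S)-1,2,3-trimethylcyclohex-3-en-1-yl]pent-2-en-1-yl]-1,2,4,5-tetramethoxybenzene, via (E)-alkenyldimethylalane 14 (not isolated)
Conditions: AlMe3 (2 equiv), Cp2ZrCl2 (0.25 equiv), ClCH2CH2Cl, 0 °C → rt; volatiles removed in vacuo; then 12 (0.9 equiv), Pd(PPh3)4 (5 mol%), THF, rt
Reagents that add atoms: none
Why: Cp2ZrCl2 and AlMe3 form a polarised methylzirconium–aluminium species that adds CH3–metal syn across the terminal alkyne of 8, placing CH3 on the internal carbon C3′ and the metal, ending on aluminium, on the terminal carbon C2′ to give (E)-alkenylalane 14. Zerovalent palladium then inserts into the benzylic C–Cl bond of 12, the alkenyl group passes from aluminium to palladium, and reductive elimination forms C1′–C2′ with retention of the alkene geometry. The closest known reaction type is the Negishi zirconium-catalysed methylalumination of terminal alkynes followed in the same pot by palladium-catalysed coupling of the alkenylalane with a benzylic chloride, a standard entry to prenylated arene and quinone side chains. No ring is closed and no stereocentre is created; the only stereochemical element set is the E geometry of C2′=C3′, fixed by the syn addition and the stereoretentive coupling, while C1 and C2 of the cyclohexene ring are remote and untouched. The step needs terminal regiochemistry, secured by the preference of the metal for the unsubstituted alkyne carbon, and chemoselectivity for the alkyne over the trisubstituted C3=C4 ring alkene, which does not carbometalate under these conditions. Transfer of alkenyl in preference to methyl is secured by stripping the excess AlMe3 before 12 and the palladium catalyst are added.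

Step 9
Reactants: 15 3-[(2E)-3-methyl-5-[(1R,2S)-1,2,3-trimethylcyclohex-3-en-1-yl]pent-2-en-1-yl]-1,2,4,5-tetramethoxybenzene
Product: 16 2,5-dimethoxy-3-[(2E)-3-methyl-5-[(1R,2S)-1,2,3-trimethylcyclohex-3-en-1-yl]pent-2-en-1-yl]cyclohexa-2,5-diene-1,4-dione
Conditions: (NH4)2Ce(NO3)6 (2.5 equiv), MeCN/H2O, 0 °C
Reagents that add atoms: water, O
Why: Oxidative demethylation with tetravalent cerium, in which two one-electron oxidations of the electron-rich arene, attack of water at two para-related methoxylated carbons and loss of two molecules of methanol should give the 2,5-dimethoxy-1,4-quinone, the brief cold conditions sparing both trisubstituted alkenes.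

Step 10
Reactants: 16 2,5-dimethoxy-3-[(2E)-3-methyl-5-[(1R,2S)-1,2,3-trimethylcyclohex-3-en-1-yl]pent-2-en-1-yl]cyclohexa-2,5-diene-1,4-dione
Product: 17 metachromin C, 2-hydroxy-5-methoxy-3-[(2E)-3-methyl-5-[(1R,2S)-1,2,3-trimethylcyclohex-3-en-1-yl]pent-2-en-1-yl]cyclohexa-2,5-diene-1,4-dione
Conditions: 70% aq. HClO4, THF, 0 °C → rt
Reagents that add atoms: water, O
Why: Acid-catalysed addition–elimination of water at a vinylogous ester, the known mono-hydrolysis of 3-alkyl-2,5-dimethoxybenzoquinones, which should select the methoxyl wedged between C1′ and a carbonyl because that group is twisted out of conjugation, leaving its carbon the more electrophilic and its hydrolysis strain-relieving.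

**Compound list**

1 | methacrolein (2-methylprop-2-enal) | CC(=C)C=O | starting material
2 | (E)-3-methylpenta-1,3-diene | C=C/C(C)=C/C | starting material
3 | (1S,2R)-1,2,3-trimethylcyclohex-3-ene-1-carbaldehyde (formyl cis to the C2 methyl) | O=C[C@@]1(C)CCC=C(C)[C@H]1C | intermediate
4 | methyl (2E)-3-[(1R,2R)-1,2,3-trimethylcyclohex-3-en-1-yl]prop-2-enoate | COC(=O)/C=C/[C@@]1(C)CCC=C(C)[C@H]1C | intermediate
5 | methyl 3-[(1R,2S)-1,2,3-trimethylcyclohex-3-en-1-yl]propanoate | COC(=O)CC[C@@]1(C)CCC=C(C)[C@H]1C | intermediate
6 | {1-methoxy-3-[(1R,2S)-1,2,3-trimethylcyclohex-3-en-1-yl]propoxy}bis(2-methylpropyl)alumane (not isolated; hemiacetal carbon undefined) | COC(CC[C@@]1(C)CCC=C(C)[C@H]1C)O[Al](CC(C)C)CC(C)C | intermediate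
7 | 3-[(1R,2S)-1,2,3-trimethylcyclohex-3-en-1-yl]propanal | O=CCC[C@@]1(C)CCC=C(C)[C@H]1C | intermediate
8 | (5R,6S)-5-(but-3-yn-1-yl)-1,5,6-trimethylcyclohex-1-ene | C#CCC[C@@]1(C)CCC=C(C)[C@H]1C | intermediate
9 | 1,2,4,5-tetramethoxybenzene | COc1cc(OC)c(OC)cc1OC | starting material
10 | (2,3,5,6-tetramethoxyphenyl)lithium (not isolated) | [Li]c1c(OC)c(OC)cc(OC)c1OC | intermediate
11 | (2,3,5,6-tetramethoxyphenyl)methanol | OCc1c(OC)c(OC)cc(OC)c1OC | intermediate
12 | 3-(chloromethyl)-1,2,4,5-tetramethoxybenzene (2,3,5,6-tetramethoxybenzyl chloride) | COc1cc(OC)c(OC)c(CCl)c1OC | intermediate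
13 | trimethylaluminium | C[Al](C)C | starting material
14 | dimethyl[(1E)-2-methyl-4-[(1R,2S)-1,2,3-trimethylcyclohex-3-en-1-yl]but-1-en-1-yl]alumane (not isolated) | C[Al](C)/C=C(C)/CC[C@@]1(C)CCC=C(C)[C@H]1C | intermediate
15 | 3-[(2E)-3-methyl-5-[(1R,2S)-1,2,3-trimethylcyclohex-3-en-1-yl]pent-2-en-1-yl]-1,2,4,5-tetramethoxybenzene | COc1cc(OC)c(OC)c(C/C=C(\C)CC[C@@]2(C)CCC=C(C)[C@H]2C)c1OC | intermediate
16 | 2,5-dimethoxy-3-[(2E)-3-methyl-5-[(1R,2S)-1,2,3-trimethylcyclohex-3-en-1-yl]pent-2-en-1-yl]cyclohexa-2,5-diene-1,4-dione | COC1=CC(=O)C(OC)=C(C/C=C(\C)CC[C@@]2(C)CCC=C(C)[C@H]2C)C1=O | intermediate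
17 | metachromin C, 2-hydroxy-5-methoxy-3-[(2E)-3-methyl-5-[(1R,2S)-1,2,3-trimethylcyclohex-3-en-1-yl]pent-2-en-1-yl]cyclohexa-2,5-diene-1,4-dione | COC1=CC(=O)C(O)=C(C/C=C(\C)CC[C@@]2(C)CCC=C(C)[C@H]2C)C1=O | target

**Count**

Total steps: 10. Longest linear sequence: 8 steps (steps 1–5, 8, 9, 10); steps 6–7 form the short arene branch.

**Steps most likely to fail**

Step 1. The cycloaddition of an α-branched enal with an acyclic diene may show incomplete enantiofacial discrimination or an eroded endo preference. The fallback sets out from 1 and 2 and returns at 3. The cycloaddition would be run with achiral Me2AlCl in CH2Cl2 at −78 °C, giving 3 as a racemate with its mirror image, (1R,2S)-1,2,3-trimethylcyclohex-3-ene-1-carbaldehyde F1. Condensation of the mixture with (1S,2S)-N,N′-dimethyl-1,2-diphenylethane-1,2-diamine (4 Å molecular sieves, Et2O) should give two diastereomeric aminals, (4S,5S)-1,3-dimethyl-4,5-diphenyl-2-[(1S,2R)-1,2,3-trimethylcyclohex-3-en-1-yl]imidazolidine F2 and (4S,5S)-1,3-dimethyl-4,5-diphenyl-2-[(1R,2S)-1,2,3-trimethylcyclohex-3-en-1-yl]imidazolidine F3. These would be separated by chromatography or crystallisation, which would also remove any exo isomer. Dilute aqueous HCl in Et2O would then hydrolyse F2 back to 3.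

Step 8. A methyl group may transfer from aluminium in place of the alkenyl group, or slow aluminium-to-palladium transmetalation may allow homocoupling and reduction of the benzylic partner. The fallback sets out from 8 and 12 and returns at 15, forming the same two bonds in separate operations. Alane 14, generated as in step 8, would be quenched with I2 in THF at −30 °C to give (5R,6S)-5-[(3E)-4-iodo-3-methylbut-3-en-1-yl]-1,5,6-trimethylcyclohex-1-ene F4 with the alkene geometry retained. Chloride 12 would be converted with zinc dust and LiCl in THF into (2,3,5,6-tetramethoxybenzyl)zinc chloride F5. Negishi coupling of F4 with F5 under Pd(PPh3)4 in THF at rt should then give 15.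

Step 10. Hydrolysis may occur at the wrong methoxyl, or the freed hydroxyl may add under acid to the C2′=C3′ alkene. The fallback sets out from 16 and returns at 17. Both vinylogous esters would be saponified with aqueous NaOH in THF/MeOH and the solution acidified to give 2,5-dihydroxy-3-[(2E)-3-methyl-5-[(1R,2S)-1,2,3-trimethylcyclohex-3-en-1-yl]pent-2-en-1-yl]cyclohexa-2,5-diene-1,4-dione F6. Brief treatment with MeOH and catalytic H2SO4 at rt should then re-etherify only the unhindered hydroxyl next to the ring C–H, since the hydroxyl flanked by C1′ resists vinylogous esterification, and so give 17.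

**Further compounds**

F1 | step 1 | (1R,2S)-1,2,3-trimethylcyclohex-3-ene-1-carbaldehyde (mirror image of 3) | O=C[C@]1(C)CCC=C(C)[C@@H]1C
F2 | step 1 | (4S,5S)-1,3-dimethyl-4,5-diphenyl-2-[(1S,2R)-1,2,3-trimethylcyclohex-3-en-1-yl]imidazolidine | CN1[C@@H](c2ccccc2)[C@H](c2ccccc2)N(C)C1[C@@]3(C)CCC=C(C)[C@H]3C
F3 | step 1 | (4S,5S)-1,3-dimethyl-4,5-diphenyl-2-[(1R,2S)-1,2,3-trimethylcyclohex-3-en-1-yl]imidazolidine | CN1[C@@H](c2ccccc2)[C@H](c2ccccc2)N(C)C1[C@]3(C)CCC=C(C)[C@@H]3C
F4 | step 8 | (5R,6S)-5-[(3E)-4-iodo-3-methylbut-3-en-1-yl]-1,5,6-trimethylcyclohex-1-ene | I/C=C(C)/CC[C@@]1(C)CCC=C(C)[C@H]1C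
F5 | step 8 | (2,3,5,6-tetramethoxybenzyl)zinc chloride | Cl[Zn]Cc1c(OC)c(OC)cc(OC)c1OC
F6 | step 10 | 2,5-dihydroxy-3-[(2E)-3-methyl-5-[(1R,2S)-1,2,3-trimethylcyclohex-3-en-1-yl]pent-2-en-1-yl]cyclohexa-2,5-diene-1,4-dione | OC1=CC(=O)C(O)=C(C/C=C(\C)CC[C@@]2(C)CCC=C(C)[C@H]2C)C1=O
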